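**Plan**

- Numbering: ring A C1 (OMe), C2 (Me), C3 (OH), C4 (acetyl), C5 (OH), C6 (CH2 bridge); ring B C1' (bridge), C2' (OH), C3' (diol chain), C4' (OH), C5' (acetyl), C6' (OH).
- Retrosynthesis: cut C5'–acetyl first (Friedel–Crafts), then ring B at C2'–C3' and C4'–C5' (C1'–C2' re-forms on ring closure). This gives a ring A-bearing 3-ethoxycyclobutenone and a chain-bearing silyl ynol ether; the cyclobutenone is cut to a ring A propanoyl ketene plus ethoxyacetylene.
- Enabling feature: ring B is a hexasubstituted benzene with oxygens on C2', C4', C6' alternating with carbon substituents on C1' (CH2 to ring A C6), C3' (chain) and C5'. A 3-alkoxyvinylketene and an ynol ether assemble exactly this pattern.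
- Forward order: ring A is finished first from 2-methylphloroglucinol (acetyl, OMe, CHO, two-carbon homologation). Ring B is then formed in one operation that joins the halves. The C5' acetyl and deprotection follow.
- Stereochemistry: the single (S) carbinol centre comes from methyl (S)-glycidate. The epoxide is opened at CH2, so the centre is never touched.

Key step: step 11

Step 1
Reactants: 1 2-methylbenzene-1,3,5-triol
Product: 2 1-(2,4,6-trihydroxy-3-methylphenyl)ethan-1-one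
Conditions: AcCl (1.05 equiv), AlCl3 (3.5 equiv), CH2Cl2/PhNO2, 0 °C to rt; aq. HCl
Reagents that add atoms: acetyl chloride CC(=O)Cl
Why: Friedel–Crafts C-acylation of the phloroglucinol nucleus, in which the two free ring positions of 1 are equivalent and the first acyl group deactivates the ring towards a second.

Step 2
Reactants: 2 1-(2,4,6-trihydroxy-3-methylphenyl)ethan-1-one
Product: 3 1-(2,6-dihydroxy-4-methoxy-3-methylphenyl)ethan-1-one
Conditions: Me2SO4 (1.0 equiv), K2CO3 (1.0 equiv), acetone, rt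
Reagents that add atoms: dimethyl sulfate COS(=O)(=O)OC
Why: Williamson O-methylation should go to the 4-OH, the only hydroxyl not hydrogen-bonded to the acetyl carbonyl and the most acidic one, as is usual for phloroacetophenones.

Step 3
Reactants: 3 1-(2,6-dihydroxy-4-methoxy-3-methylphenyl)ethan-1-one
Product: 5 3-acetyl-2,4-dihydroxy-6-methoxy-5-methylbenzaldehyde, via iminium chloride 4 (not isolated)
Conditions: POCl3, DMF, EtOAc, 0 °C to rt; then H2O, 50 °C
Reagents that add atoms: N,N-dimethylformamide CN(C)C=O; water O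
Why: Vilsmeier–Haack formylation at the single unsubstituted ring position, which is flanked by OH and OMe and is the standard entry to formyl acylphloroglucinols.

Step 4
Reactants: 5 3-acetyl-2,4-dihydroxy-6-methoxy-5-methylbenzaldehyde
Product: 6 3-acetyl-2,4-bis(benzyloxy)-6-methoxy-5-methylbenzaldehyde
Conditions: BnBr (2.5 equiv), K2CO3, DMF, 60 °C
Reagents that add atoms: benzyl bromide BrCc1ccccc1
Why: Williamson benzylation in warm DMF overcomes the chelated hydroxyls and gives ethers that survive the ketene chemistry and are later removed by BCl3.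

Step 5
Reactants: 6 3-acetyl-2,4-bis(benzyloxy)-6-methoxy-5-methylbenzaldehyde
Product: 9 3-[3-acetyl-2,4-bis(benzyloxy)-6-methoxy-5-methylphenyl]propanoic acid, via arylidene Meldrum's acid 7 (not isolated), via arylmethyl Meldrum's acid 8 (not isolated)
Conditions: Meldrum's acid (1.2 equiv), HCO2H/Et3N (5:2), 95 °C
Reagents that add atoms: Meldrum's acid CC1(C)OC(=O)CC(=O)O1
Why: Knoevenagel condensation, conjugate hydride transfer from triethylammonium formate and decarboxylative ring opening in one pot is an established aldehyde-to-3-arylpropanoic acid homologation, and it avoids a hydrogenation that would endanger the benzyl ethers.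

Step 6
Reactants: 9 3-[3-acetyl-2,4-bis(benzyloxy)-6-methoxy-5-methylphenyl]propanoic acid; 10 ethoxyacetylene
Product: 13 4-{[3-acetyl-2,4-bis(benzyloxy)-6-methoxy-5-methylphenyl]methyl}-3-ethoxycyclobut-2-en-1-one (racemic at C4), via acid chloride 11 (not isolated), via ketene 12 (not isolated)
Conditions: (COCl)2, DMF (cat.), CH2Cl2, 0 °C to rt, evaporate; then slow addition to 10 (3 equiv), Et3N, CH2Cl2, rt
Reagents that add atoms: none
Why: Dehydrochlorination gives the monoalkylketene, which undergoes the known ketene–alkoxyalkyne [2+2] cycloaddition with the ynol ether CH carbon bonding to the ketene carbonyl carbon, giving the 4-substituted 3-ethoxycyclobutenone.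

Step 7
Reactants: 14 methyl (2S)-oxirane-2-carboxylate
Product: 16 2-[(2S)-oxiran-2-yl]propan-2-ol, via epoxy ketone 15 (not isolated)
Conditions: MeMgCl (2.2 equiv), THF, −78 to −40 °C; sat. NH4Cl
Reagents that add atoms: methylmagnesium chloride C[Mg]Cl
Why: Double Grignard addition to the ester is much faster than epoxide opening at low temperature, and the stereocentre is not involved.

Step 8
Reactants: 16 2-[(2S)-oxiran-2-yl]propan-2-ol
Product: 17 (3S)-2-methylhex-5-yne-2,3-diol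
Conditions: HC≡CH, n-BuLi (4 equiv), THF, −78 °C; BF3·OEt2 (3 equiv); then 16, −78 °C; sat. NH4Cl
Reagents that add atoms: acetylene C#C
Why: Yamaguchi-type BF3-promoted epoxide opening by LiC≡CH occurs at the CH2 carbon at −78 °C, so the carbinol centre keeps its configuration and the cold, BF3-complexed alkoxide should not undergo Payne rearrangement.

Step 9
Reactants: 17 (3S)-2-methylhex-5-yne-2,3-diol
Product: 18 (5S)-2,2,4,4-tetramethyl-5-(prop-2-yn-1-yl)-1,3-dioxolane
Conditions: Me2C(OMe)2, PPTS (cat.), CH2Cl2, rt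
Reagents that add atoms: 2,2-dimethoxypropane COC(C)(C)OC
Why: Acid-catalysed transketalisation gives the acetonide, the diol protection that tolerates the organolithium and peroxide reagents of the next step.

Step 10
Reactants: 18 (5S)-2,2,4,4-tetramethyl-5-(prop-2-yn-1-yl)-1,3-dioxolane
Product: 21 tri(propan-2-yl)({3-[(4S)-2,2,5,5-tetramethyl-1,3-dioxolan-4-yl]prop-1-yn-1-yl}oxy)silane, via lithium acetylide 19 (not isolated), via lithium ynolate 20 (not isolated)
Conditions: n-BuLi, THF, −78 °C; LiOOt-Bu (from t-BuOOH and LiN(SiMe3)2), −78 to 0 °C; i-Pr3SiOTf, −78 to 0 °C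
Reagents that add atoms: tert-butyl hydroperoxide CC(C)(C)OO; triisopropylsilyl trifluoromethanesulfonate CC(C)[Si](OS(=O)(=O)C(F)(F)F)(C(C)C)C(C)C
Why: Oxidation of a lithium acetylide by lithium tert-butyl peroxide to the ynolate, followed by O-silylation with a bulky silyl triflate, is the established preparation of triisopropylsilyl ynol ethers.

Step 11
Reactants: 13 4-{[3-acetyl-2,4-bis(benzyloxy)-6-methoxy-5-methylphenyl]methyl}-3-ethoxycyclobut-2-en-1-one; 21 tri(propan-2-yl)({3-[(4S)-2,2,5,5-tetramethyl-1,3-dioxolan-4-yl]prop-1-yn-1-yl}oxy)silane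
Product: 26 1-{2,6-bis(benzyloxy)-3-[(6-ethoxy-2-hydroxy-3-{[(4S)-2,2,5,5-tetramethyl-1,3-dioxolan-4-yl]methyl}-4-{[tri(propan-2-yl)silyl]oxy}phenyl)methyl]-4-methoxy-5-methylphenyl}ethan-1-one, via vinylketene 22 (not isolated), via alkenylcyclobutenone 23 (not isolated), via dienylketene 24 (not isolated), via cyclohexadienone 25 (not isolated)
Conditions: 21 (1.5 equiv), toluene (degassed), 80 °C then 110 °C
Reagents that add atoms: none
Why: Thermal four-electron conrotatory opening of 13 gives vinylketene 22, which undergoes [2+2] cycloaddition with 21 to alkenylcyclobutenone 23 (forming C2'–C3' and C4'–C5'); 23 opens to dienylketene 24, which closes ring B by a thermal disrotatory six-electron electrocyclisation (C1'–C2') to cyclohexadienone 25 and tautomerises to phenol 26. The closest known reaction type is the Danheiser benzannulation of cyclobutenones with silyl ynol ethers. No stereocentre is created, because C4 of 13 and the sp3 ring carbons of 23 and 25 become sp2 on aromatisation and the dioxolane centre is a spectator. The one selectivity needed is the orientation of the ketene–ynol ether cycloaddition, and the polarisation of 21 secures it: its carbon β to oxygen, which carries the CH2 chain, bonds to the electrophilic ketene carbon, placing the chain at C3' beside the new phenol and the siloxy group at C4'. A silyl rather than an ethyl ynol ether is used because it cannot lose an alkene by retro-ene fragmentation at the temperature the push–pull cyclobutenone needs to open, and because it leaves O-4' as an ether that BCl3 does not chelate.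

Step 12
Reactants: 26 ring B phenol with the chain as acetonide (name as in step 11)
Product: 27 1-{2,6-bis(benzyloxy)-3-[(3-[(2S)-2,3-dihydroxy-3-methylbutyl]-6-ethoxy-2-hydroxy-4-{[tri(propan-2-yl)silyl]oxy}phenyl)methyl]-4-methoxy-5-methylphenyl}ethan-1-one
Conditions: AcOH/H2O (4:1), 45 °C
Reagents that add atoms: none
Why: Mild acid hydrolysis of the acetonide should spare aryl silyl and benzyl ethers and is too weak to ionise the tertiary alcohol.

Step 13
Reactants: 27 ring B phenol with the free (2S)-diol chain (name as in step 12)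
Product: 28 (4S)-4-[(3-{[3-acetyl-2,4-bis(benzyloxy)-6-methoxy-5-methylphenyl]methyl}-4-ethoxy-2-hydroxy-6-{[tri(propan-2-yl)silyl]oxy}phenyl)methyl]-5,5-dimethyl-1,3-dioxolan-2-one
Conditions: CDI (1.3 equiv), DMAP (cat.), THF, 50 °C
Reagents that add atoms: 1,1'-carbonyldiimidazole O=C(n1ccnc1)n1ccnc1
Why: Carbonylation of the 1,2-diol to the five-membered cyclic carbonate (the thermodynamic sink, into which any aryl imidazolide at O-2' should funnel) masks both hydroxyls as an electron-poor group that resists ionisation and pinacol shift under the Lewis acids of steps 14 and 15.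

Step 14
Reactants: 28 cyclic carbonate with C5' unsubstituted (name as in step 13)
Product: 29 (4S)-4-[(5-acetyl-3-{[3-acetyl-2,4-bis(benzyloxy)-6-methoxy-5-methylphenyl]methyl}-4-ethoxy-2-hydroxy-6-{[tri(propan-2-yl)silyl]oxy}phenyl)methyl]-5,5-dimethyl-1,3-dioxolan-2-one
Conditions: AcCl (1.5 equiv), SnCl4 (2 equiv), CH2Cl2, −78 to −30 °C
Reagents that add atoms: acetyl chloride CC(=O)Cl
Why: Friedel–Crafts acylation can only occur at C5', the sole unsubstituted aromatic position of the ring A–ring B core, which is para to the free C2' hydroxyl and ortho to two oxygen substituents; any O-2' acetate formed alongside would be cleaved in step 16.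

Step 15
Reactants: 29 C5' methyl ketone (name as in step 14)
Product: 30 (4S)-4-[(5-acetyl-3-{[3-acetyl-2,4-dihydroxy-6-methoxy-5-methylphenyl]methyl}-2,4-dihydroxy-6-{[tri(propan-2-yl)silyl]oxy}phenyl)methyl]-5,5-dimethyl-1,3-dioxolan-2-one
Conditions: BCl3 (8 equiv), C6HMe5 (6 equiv), CH2Cl2, −78 to 0 °C; MeOH, then H2O
Reagents that add atoms: none
Why: BCl3 cleaves the aryl benzyl ethers (pentamethylbenzene traps the benzyl cation) and, through a six-membered chelate with the C5' acetyl carbonyl, the ortho ethyl ether at O-6', whereas the hindered, weakly basic silyl ether at O-4' and the unchelated ring A methyl ether should persist.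

Step 16
Reactants: 30 silyl ether carbonate (name as in step 15)
Product: 31 1-{3-[(3-acetyl-2,4-dihydroxy-6-methoxy-5-methylphenyl)methyl]-5-[(2S)-2,3-dihydroxy-3-methylbutyl]-2,4,6-trihydroxyphenyl}ethan-1-one
Conditions: K2CO3, MeOH, argon, 0 °C to rt; pH 5 phosphate buffer
Reagents that add atoms: none
Why: Base-mediated methanolysis removes the cyclic carbonate and the aryl silyl ether (a phenoxide ortho to an acyl group is a good leaving group) under non-acidic conditions that cannot cyclise the diol onto a neighbouring phenol, and the stereocentre is untouched.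

**Compound list**

1 | 2-methylbenzene-1,3,5-triol | Cc1c(O)cc(O)cc1O | starting material
2 | 1-(2,4,6-trihydroxy-3-methylphenyl)ethan-1-one | CC(=O)c1c(O)cc(O)c(C)c1O | intermediate
3 | 1-(2,6-dihydroxy-4-methoxy-3-methylphenyl)ethan-1-one | CC(=O)c1c(O)cc(OC)c(C)c1O | intermediate
4 | [(3-acetyl-2,4-dihydroxy-6-methoxy-5-methylphenyl)methylidene]dimethylammonium chloride | CC(=O)c1c(O)c(C=[N+](C)C)c(OC)c(C)c1O.[Cl-] | intermediate
5 | 3-acetyl-2,4-dihydroxy-6-methoxy-5-methylbenzaldehyde | CC(=O)c1c(O)c(C=O)c(OC)c(C)c1O | intermediate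
6 | 3-acetyl-2,4-bis(benzyloxy)-6-methoxy-5-methylbenzaldehyde | CC(=O)c1c(OCc2ccccc2)c(C=O)c(OC)c(C)c1OCc1ccccc1 | intermediate
7 | 5-{[3-acetyl-2,4-bis(benzyloxy)-6-methoxy-5-methylphenyl]methylidene}-2,2-dimethyl-1,3-dioxane-4,6-dione | CC(=O)c1c(OCc2ccccc2)c(C=C2C(=O)OC(C)(C)OC2=O)c(OC)c(C)c1OCc1ccccc1 | intermediate
8 | 5-{[3-acetyl-2,4-bis(benzyloxy)-6-methoxy-5-methylphenyl]methyl}-2,2-dimethyl-1,3-dioxane-4,6-dione | CC(=O)c1c(OCc2ccccc2)c(CC2C(=O)OC(C)(C)OC2=O)c(OC)c(C)c1OCc1ccccc1 | intermediate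
9 | 3-[3-acetyl-2,4-bis(benzyloxy)-6-methoxy-5-methylphenyl]propanoic acid | CC(=O)c1c(OCc2ccccc2)c(CCC(=O)O)c(OC)c(C)c1OCc1ccccc1 | intermediate
10 | ethoxyacetylene | CCOC#C | starting material
11 | 3-[3-acetyl-2,4-bis(benzyloxy)-6-methoxy-5-methylphenyl]propanoyl chloride | CC(=O)c1c(OCc2ccccc2)c(CCC(=O)Cl)c(OC)c(C)c1OCc1ccccc1 | intermediate
12 | 3-[3-acetyl-2,4-bis(benzyloxy)-6-methoxy-5-methylphenyl]prop-1-en-1-one (ketene) | CC(=O)c1c(OCc2ccccc2)c(CC=C=O)c(OC)c(C)c1OCc1ccccc1 | intermediate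
13 | 4-{[3-acetyl-2,4-bis(benzyloxy)-6-methoxy-5-methylphenyl]methyl}-3-ethoxycyclobut-2-en-1-one, racemic at C4 | CCOC1=CC(=O)C1Cc1c(OC)c(C)c(OCc2ccccc2)c(C(C)=O)c1OCc1ccccc1 | intermediate
14 | methyl (2S)-oxirane-2-carboxylate | COC(=O)[C@@H]1CO1 | starting material
15 | 1-[(2S)-oxiran-2-yl]ethan-1-one | CC(=O)[C@@H]1CO1 | intermediate
16 | 2-[(2S)-oxiran-2-yl]propan-2-ol | CC(C)(O)[C@@H]1CO1 | intermediate
17 | (3S)-2-methylhex-5-yne-2,3-diol | CC(C)(O)[C@@H](O)CC#C | intermediate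
18 | (5S)-2,2,4,4-tetramethyl-5-(prop-2-yn-1-yl)-1,3-dioxolane | C#CC[C@H]1C(C)(C)OC(C)(C)O1 | intermediate
19 | lithium acetylide of 18 | [Li]C#CC[C@H]1C(C)(C)OC(C)(C)O1 | intermediate
20 | lithium 3-[(4S)-2,2,5,5-tetramethyl-1,3-dioxolan-4-yl]prop-1-yn-1-olate | [Li]OC#CC[C@H]1C(C)(C)OC(C)(C)O1 | intermediate
21 | tri(propan-2-yl)({3-[(4S)-2,2,5,5-tetramethyl-1,3-dioxolan-4-yl]prop-1-yn-1-yl}oxy)silane | CC(C)[Si](OC#CC[C@H]1C(C)(C)OC(C)(C)O1)(C(C)C)C(C)C | intermediate
22 | (3Z)-5-[3-acetyl-2,4-bis(benzyloxy)-6-methoxy-5-methylphenyl]-3-ethoxypenta-1,3-dien-1-one | O=C=C/C(OCC)=C/Cc1c(OC)c(C)c(OCc2ccccc2)c(C(C)=O)c1OCc1ccccc1 | intermediate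
23 | 4-{(1Z)-3-[3-acetyl-2,4-bis(benzyloxy)-6-methoxy-5-methylphenyl]-1-ethoxyprop-1-en-1-yl}-2-{[(4S)-2,2,5,5-tetramethyl-1,3-dioxolan-4-yl]methyl}-3-{[tri(propan-2-yl)silyl]oxy}cyclobut-2-en-1-one, both configurations at C4 | O=C1C(C[C@H]2C(C)(C)OC(C)(C)O2)=C(O[Si](C(C)C)(C(C)C)C(C)C)C1/C(OCC)=C/Cc1c(OC)c(C)c(OCc2ccccc2)c(C(C)=O)c1OCc1ccccc1 | intermediate
24 | (3E,5Z)-7-[3-acetyl-2,4-bis(benzyloxy)-6-methoxy-5-methylphenyl]-5-ethoxy-2-{[(4S)-2,2,5,5-tetramethyl-1,3-dioxolan-4-yl]methyl}-3-{[tri(propan-2-yl)silyl]oxy}hepta-1,3,5-trien-1-one | O=C=C(C[C@H]1C(C)(C)OC(C)(C)O1)/C(O[Si](C(C)C)(C(C)C)C(C)C)=C\C(OCC)=C\Cc1c(OC)c(C)c(OCc2ccccc2)c(C(C)=O)c1OCc1ccccc1 | intermediate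
25 | 6-{[3-acetyl-2,4-bis(benzyloxy)-6-methoxy-5-methylphenyl]methyl}-5-ethoxy-2-{[(4S)-2,2,5,5-tetramethyl-1,3-dioxolan-4-yl]methyl}-3-{[tri(propan-2-yl)silyl]oxy}cyclohexa-2,4-dien-1-one, both configurations at C6 | O=C1C(C[C@H]2C(C)(C)OC(C)(C)O2)=C(O[Si](C(C)C)(C(C)C)C(C)C)C=C(OCC)C1Cc1c(OC)c(C)c(OCc2ccccc2)c(C(C)=O)c1OCc1ccccc1 | intermediate
26 | 1-{2,6-bis(benzyloxy)-3-[(6-ethoxy-2-hydroxy-3-{[(4S)-2,2,5,5-tetramethyl-1,3-dioxolan-4-yl]methyl}-4-{[tri(propan-2-yl)silyl]oxy}phenyl)methyl]-4-methoxy-5-methylphenyl}ethan-1-one | CCOc1cc(O[Si](C(C)C)(C(C)C)C(C)C)c(C[C@H]2C(C)(C)OC(C)(C)O2)c(O)c1Cc1c(OC)c(C)c(OCc2ccccc2)c(C(C)=O)c1OCc1ccccc1 | intermediate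
27 | 1-{2,6-bis(benzyloxy)-3-[(3-[(2S)-2,3-dihydroxy-3-methylbutyl]-6-ethoxy-2-hydroxy-4-{[tri(propan-2-yl)silyl]oxy}phenyl)methyl]-4-methoxy-5-methylphenyl}ethan-1-one | CCOc1cc(O[Si](C(C)C)(C(C)C)C(C)C)c(C[C@H](O)C(C)(C)O)c(O)c1Cc1c(OC)c(C)c(OCc2ccccc2)c(C(C)=O)c1OCc1ccccc1 | intermediate
28 | (4S)-4-[(3-{[3-acetyl-2,4-bis(benzyloxy)-6-methoxy-5-methylphenyl]methyl}-4-ethoxy-2-hydroxy-6-{[tri(propan-2-yl)silyl]oxy}phenyl)methyl]-5,5-dimethyl-1,3-dioxolan-2-one | CCOc1cc(O[Si](C(C)C)(C(C)C)C(C)C)c(C[C@H]2C(C)(C)OC(=O)O2)c(O)c1Cc1c(OC)c(C)c(OCc2ccccc2)c(C(C)=O)c1OCc1ccccc1 | intermediate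
29 | (4S)-4-[(5-acetyl-3-{[3-acetyl-2,4-bis(benzyloxy)-6-methoxy-5-methylphenyl]methyl}-4-ethoxy-2-hydroxy-6-{[tri(propan-2-yl)silyl]oxy}phenyl)methyl]-5,5-dimethyl-1,3-dioxolan-2-one | CCOc1c(C(C)=O)c(O[Si](C(C)C)(C(C)C)C(C)C)c(C[C@H]2C(C)(C)OC(=O)O2)c(O)c1Cc1c(OC)c(C)c(OCc2ccccc2)c(C(C)=O)c1OCc1ccccc1 | intermediate
30 | (4S)-4-[(5-acetyl-3-{[3-acetyl-2,4-dihydroxy-6-methoxy-5-methylphenyl]methyl}-2,4-dihydroxy-6-{[tri(propan-2-yl)silyl]oxy}phenyl)methyl]-5,5-dimethyl-1,3-dioxolan-2-one | Oc1c(C(C)=O)c(O[Si](C(C)C)(C(C)C)C(C)C)c(C[C@H]2C(C)(C)OC(=O)O2)c(O)c1Cc1c(OC)c(C)c(O)c(C(C)=O)c1O | intermediate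
31 | 1-{3-[(3-acetyl-2,4-dihydroxy-6-methoxy-5-methylphenyl)methyl]-5-[(2S)-2,3-dihydroxy-3-methylbutyl]-2,4,6-trihydroxyphenyl}ethan-1-one (CNP0353610.1) | COc1c(C)c(O)c(C(C)=O)c(O)c1Cc1c(O)c(C[C@H](O)C(C)(C)O)c(O)c(C(C)=O)c1O | target

**Step count and risks**

Total step count: 16. Longest linear sequence: 12 steps (steps 1–6 and 11–16 from 2-methylbenzene-1,3,5-triol); steps 7–10 form the convergent branch.

Steps most likely to fail:

Step 11. The vinylogous-ester cyclobutenone may open too slowly, so that degradation of 13 or oligomerisation of 21 outruns capture of the vinylketene. The fallback sets out from 9 and comes back at 26. It generates vinylketene 22 without the cyclobutenone, by 1,4-dehydrochlorination of an unsaturated acid chloride. Acid 9 would be homologated by C-acylation of magnesium ethyl malonate (CDI; KO2CCH2CO2Et, MgCl2, Et3N) to the β-keto ester ethyl 5-[3-acetyl-2,4-bis(benzyloxy)-6-methoxy-5-methylphenyl]-3-oxopentanoate F1. HC(OEt)3 with catalytic H2SO4 in EtOH would convert this into the enol ether ethyl (2E)-5-[3-acetyl-2,4-bis(benzyloxy)-6-methoxy-5-methylphenyl]-3-ethoxypent-2-enoate F2. Saponification (KOH, aqueous EtOH) would give (2E)-5-[3-acetyl-2,4-bis(benzyloxy)-6-methoxy-5-methylphenyl]-3-ethoxypent-2-enoic acid F3, and (COCl)2 would give (2E)-5-[3-acetyl-2,4-bis(benzyloxy)-6-methoxy-5-methylphenyl]-3-ethoxypent-2-enoyl chloride F4. Et3N in toluene at rt to 80 °C in the presence of 21 would remove HCl across C2–C4 to give 22, which would be intercepted as before and carried through 23, 24 and 25 to 26.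

Step 15. Chelation-assisted loss of the silyl group at O-4' could come before de-ethylation, leaving the ethyl ether as an unactivated second ortho ether next to a boron-chelated phenoxide; warming to force it would put the hindered ring A methyl ether at risk. The fallback sets out from 29 and comes back at 31. It changes the mask on O-4' from silyl to acetyl. Bu4NF buffered with AcOH would desilylate 29 to (4S)-4-[(5-acetyl-3-{[3-acetyl-2,4-bis(benzyloxy)-6-methoxy-5-methylphenyl]methyl}-4-ethoxy-2,6-dihydroxyphenyl)methyl]-5,5-dimethyl-1,3-dioxolan-2-one F5. Ac2O, Et3N and DMAP would give its O-2',O-4'-diacetate F6, whose ortho acetate cannot form a phenoxyboron chelate. BCl3 with C6HMe5 should then remove the ethyl and both benzyl groups to give the O-2',O-4'-diacetate of the ring A diol and C6' phenol F7. K2CO3 in methanol would cleave the acetates and the carbonate to give 31.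

Step 14. The acylium ion may enter the doubly flanked C5' only sluggishly, while SnCl4 strips the chelated ring A benzyl ethers and the benzyl cations alkylate the same position. The fallback sets out from 28 and comes back at 29. It introduces the two carbons by cross-coupling. N-Iodosuccinimide in MeCN would iodinate 28 para to the free hydroxyl to give (4S)-4-[(3-{[3-acetyl-2,4-bis(benzyloxy)-6-methoxy-5-methylphenyl]methyl}-4-ethoxy-2-hydroxy-5-iodo-6-{[tri(propan-2-yl)silyl]oxy}phenyl)methyl]-5,5-dimethyl-1,3-dioxolan-2-one F8. Stille coupling with tributyl(1-ethoxyvinyl)stannane (Pd(PPh3)4 as the zerovalent palladium source, CuI, CsF, DMF) would give the 5-(1-ethoxyethenyl) analogue F9. 1 M HCl in THF would hydrolyse the enol ether to methyl ketone 29.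

Further compounds
F1 | step 11 | ethyl 5-[3-acetyl-2,4-bis(benzyloxy)-6-methoxy-5-methylphenyl]-3-oxopentanoate | CCOC(=O)CC(=O)CCc1c(OC)c(C)c(OCc2ccccc2)c(C(C)=O)c1OCc1ccccc1
F2 | step 11 | ethyl (2E)-5-[3-acetyl-2,4-bis(benzyloxy)-6-methoxy-5-methylphenyl]-3-ethoxypent-2-enoate | CCOC(=O)/C=C(/OCC)CCc1c(OC)c(C)c(OCc2ccccc2)c(C(C)=O)c1OCc1ccccc1
F3 | step 11 | (2E)-5-[3-acetyl-2,4-bis(benzyloxy)-6-methoxy-5-methylphenyl]-3-ethoxypent-2-enoic acid | OC(=O)/C=C(/OCC)CCc1c(OC)c(C)c(OCc2ccccc2)c(C(C)=O)c1OCc1ccccc1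
F4 | step 11 | (2E)-5-[3-acetyl-2,4-bis(benzyloxy)-6-methoxy-5-methylphenyl]-3-ethoxypent-2-enoyl chloride | ClC(=O)/C=C(/OCC)CCc1c(OC)c(C)c(OCc2ccccc2)c(C(C)=O)c1OCc1ccccc1
F5 | step 15 | (4S)-4-[(5-acetyl-3-{[3-acetyl-2,4-bis(benzyloxy)-6-methoxy-5-methylphenyl]methyl}-4-ethoxy-2,6-dihydroxyphenyl)methyl]-5,5-dimethyl-1,3-dioxolan-2-one | CCOc1c(C(C)=O)c(O)c(C[C@H]2C(C)(C)OC(=O)O2)c(O)c1Cc1c(OC)c(C)c(OCc2ccccc2)c(C(C)=O)c1OCc1ccccc1
F6 | step 15 | O-2',O-4'-diacetate of F5 | CCOc1c(C(C)=O)c(OC(C)=O)c(C[C@H]2C(C)(C)OC(=O)O2)c(OC(C)=O)c1Cc1c(OC)c(C)c(OCc2ccccc2)c(C(C)=O)c1OCc1ccccc1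
F7 | step 15 | O-2',O-4'-diacetate of the de-ethylated and debenzylated carbonate (ring A 3,5-diol and C6' phenol free) | CC(=O)Oc1c(C[C@H]2C(C)(C)OC(=O)O2)c(OC(C)=O)c(C(C)=O)c(O)c1Cc1c(OC)c(C)c(O)c(C(C)=O)c1O
F8 | step 14 | (4S)-4-[(3-{[3-acetyl-2,4-bis(benzyloxy)-6-methoxy-5-methylphenyl]methyl}-4-ethoxy-2-hydroxy-5-iodo-6-{[tri(propan-2-yl)silyl]oxy}phenyl)methyl]-5,5-dimethyl-1,3-dioxolan-2-one | CCOc1c(I)c(O[Si](C(C)C)(C(C)C)C(C)C)c(C[C@H]2C(C)(C)OC(=O)O2)c(O)c1Cc1c(OC)c(C)c(OCc2ccccc2)c(C(C)=O)c1OCc1ccccc1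
F9 | step 14 | (4S)-4-[(3-{[3-acetyl-2,4-bis(benzyloxy)-6-methoxy-5-methylphenyl]methyl}-4-ethoxy-5-(1-ethoxyethenyl)-2-hydroxy-6-{[tri(propan-2-yl)silyl]oxy}phenyl)methyl]-5,5-dimethyl-1,3-dioxolan-2-one | CCOc1c(C(=C)OCC)c(O[Si](C(C)C)(C(C)C)C(C)C)c(C[C@H]2C(C)(C)OC(=O)O2)c(O)c1Cc1c(OC)c(C)c(OCc2ccccc2)c(C(C)=O)c1OCc1ccccc1
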